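**Plan**
- Enabling feature: in the pyranone ring the ketone carbon C4 sits between arene carbon C4a and the methyl-bearing C3, which adjoins the O1–C2(H)CH3 unit. C4 can therefore begin as a formyl carbon on C4a, and C3 with its methyl as the vinyl group of an (S)-but-3-en-2-yl ether on O1.
- Retrosynthetic cuts, in order: the two MOM ethers; C3–C4 (carbene-catalysed hydroacylation); O1–C2 (Mitsunobu ether); the methyl ester is re-tied to O1 as a dihydrocoumarin lactone; then the formyl carbon on C4a, the prenyl group on C6 and the coumarin ring (Pechmann) fall back to phloroglucinol and ethyl 3-oxohexanoate.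
- Forward order of rings: the coumarin ring is made first and acts as a temporary ring that singles out O1 among three phenolic oxygens. Formyl, prenyl and MOM groups are placed around it, the lactone is opened to the methyl ester, O1 is etherified, and the pyranone ring (the only ring of the target) is closed last.
- Stereochemistry: the side-chain centre comes from a CuH/(R)-DTBM-SEGPHOS conjugate reduction (catalyst control). C2 comes from (R)-but-3-en-2-ol with Mitsunobu inversion. C3 is set from C2 in the ring closure and secured by base equilibration to the 2,3-trans, (2S,3S), isomer.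

Key step: step 9

Numbering: the plan and compounds 14–17 use the chromanone numbering of the target (O1, C2, C3, C4, C4a, C5–C8, C8a). Intermediates 3–11 use chromen-2-one numbering, in which C8 is the later C4a, C6 the later C6, O1 the later O1, and the 5- and 7-oxygens the later 7- and 5-oxygens.

Assumption: the (R) antipode of DTBM-SEGPHOS is taken to send hydride to the Re face of C4 in step 5, by analogy with other 4-substituted coumarins; if a first run shows the opposite sense, the (S) ligand is used and nothing else changes.

**Route**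

Step 1
Reactants: 1 phloroglucinol; 2 ethyl 3-oxohexanoate
Product: 3 5,7-dihydroxy-4-propyl-2H-chromen-2-one
Conditions: conc. H2SO4, 0 °C to rt; poured onto ice
Reagents that add atoms: none
Why: Pechmann condensation: acid-promoted transesterification, ring C-alkylation by the ketone and dehydration close the pyranone, and the threefold symmetry of 1 allows only one regioisomer.

Step 2
Reactants: 3 5,7-dihydroxy-4-propyl-2H-chromen-2-one
Product: 5 5,7-dihydroxy-2-oxo-4-propyl-2H-chromene-8-carbaldehyde, via iminium chloride 4 (not isolated)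
Conditions: N-methylformanilide, POCl3, ClCH2CH2Cl, 0 to 75 °C; then H2O, 60 °C
Reagents that add atoms: N-methylformanilide, CN(C=O)c1ccccc1 (formyl carbon); water, O (carbonyl oxygen)
Why: Vilsmeier–Haack formylation: the chloroiminium ion attacks C8, between the 7-hydroxyl and the ring oxygen, which is the position at which 5,7-dihydroxy-4-alkylcoumarins are known to be formylated, and the first formyl group deactivates the ring against a second one.

Step 3
Reactants: 5 5,7-dihydroxy-2-oxo-4-propyl-2H-chromene-8-carbaldehyde; 6 1-bromo-3-methylbut-2-ene (prenyl bromide)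
Product: 7 5,7-dihydroxy-6-(3-methylbut-2-en-1-yl)-2-oxo-4-propyl-2H-chromene-8-carbaldehyde
Conditions: DBU (2 equiv), 6 (1.05 equiv), THF, 0 °C to rt
Reagents that add atoms: none
Why: C-alkylation of an ambident phenoxide (C-prenylation of an acylphloroglucinol-type ring): C6 is the only unsubstituted ring carbon and lies between two phenoxide oxygens, so the allylic bromide should be taken up there, with about one equivalent of bromide limiting O- and double alkylation.

Step 4
Reactants: 7 5,7-dihydroxy-6-(3-methylbut-2-en-1-yl)-2-oxo-4-propyl-2H-chromene-8-carbaldehyde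
Product: 8 5,7-bis(methoxymethoxy)-6-(3-methylbut-2-en-1-yl)-2-oxo-4-propyl-2H-chromene-8-carbaldehyde
Conditions: NaH (2.2 equiv), MOMCl (2.5 equiv), THF–DMF, 0 °C to rt
Reagents that add atoms: chloromethyl methyl ether, COCCl
Why: Williamson-type O-alkylation: both sodium phenoxides, including the one hydrogen-bonded to the aldehyde, are capped by the reactive chloromethyl ether, which removes the acidic protons before the hydride step and gives base-stable, acid-labile acetals.

Step 5
Reactants: 8 5,7-bis(methoxymethoxy)-6-(3-methylbut-2-en-1-yl)-2-oxo-4-propyl-2H-chromene-8-carbaldehyde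
Product: 10 (4S)-8-(hydroxymethyl)-5,7-bis(methoxymethoxy)-6-(3-methylbut-2-en-1-yl)-4-propyl-3,4-dihydro-2H-chromen-2-one, via hydroxymethyl coumarin 9 (not isolated)
Conditions: Cu(OAc)2·H2O (5 mol %), (R)-DTBM-SEGPHOS (5 mol %), (EtO)2MeSiH (4 equiv), t-BuOH (3 equiv), toluene, 0 °C to rt; aqueous NaHCO3 work-up
Reagents that add atoms: none
Why: Copper hydride asymmetric conjugate reduction: the ligated CuH first reduces the aldehyde (1,2) and then adds hydride to C4 of the unsaturated lactone on the Re face chosen by the bisphosphine, with t-BuOH protonating the copper alkoxide and enolate, which sets the (4S) centre and leaves the isolated prenyl alkene untouched.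

Step 6
Reactants: 10 (4S)-8-(hydroxymethyl)-5,7-bis(methoxymethoxy)-6-(3-methylbut-2-en-1-yl)-4-propyl-3,4-dihydro-2H-chromen-2-one
Product: 11 (4S)-5,7-bis(methoxymethoxy)-6-(3-methylbut-2-en-1-yl)-2-oxo-4-propyl-3,4-dihydro-2H-chromene-8-carbaldehyde
Conditions: activated MnO2 (excess), CH2Cl2, rt
Reagents that add atoms: none
Why: MnO2 oxidation of a benzylic alcohol: the electron-rich benzylic carbinol is returned to the aldehyde under neutral conditions that should not touch the lactone, the MOM ethers, the prenyl group or the C4 centre.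

Step 7
Reactants: 11 (4S)-5,7-bis(methoxymethoxy)-6-(3-methylbut-2-en-1-yl)-2-oxo-4-propyl-3,4-dihydro-2H-chromene-8-carbaldehyde
Product: 12 methyl (3S)-3-[3-formyl-2-hydroxy-4,6-bis(methoxymethoxy)-5-(3-methylbut-2-en-1-yl)phenyl]hexanoate
Conditions: NaOMe (1.1 equiv), MeOH, 0 °C; then AcOH (1.1 equiv), cold work-up, used at once
Reagents that add atoms: methanol, CO, delivered as sodium methoxide, C[O-].[Na+]
Why: Base-mediated transesterification (lactone methanolysis): methoxide opens the aryl ester because the leaving phenoxide is stabilised by the ortho formyl group and is a poor nucleophile for reclosure, and the stereocentre, being β to the carbonyl, cannot epimerise.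

Step 8
Reactants: 12 methyl (3S)-3-[3-formyl-2-hydroxy-4,6-bis(methoxymethoxy)-5-(3-methylbut-2-en-1-yl)phenyl]hexanoate; 13 (2R)-but-3-en-2-ol
Product: 14 methyl (3S)-3-[2-[(2S)-but-3-en-2-yloxy]-3-formyl-4,6-bis(methoxymethoxy)-5-(3-methylbut-2-en-1-yl)phenyl]hexanoate
Conditions: PPh3, DIAD, 13 (1.5 equiv), THF, 0 °C to rt
Reagents that add atoms: none
Why: Mitsunobu reaction: the phenol, made acidic by the ortho aldehyde, displaces the oxyphosphonium derivative of 13 by SN2 with inversion, turning the (R) carbinol into the (S) aryl ether that becomes C2.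

Step 9
Reactants: 14 methyl (3S)-3-[2-[(2S)-but-3-en-2-yloxy]-3-formyl-4,6-bis(methoxymethoxy)-5-(3-methylbut-2-en-1-yl)phenyl]hexanoate
Product: 16 methyl (3S)-3-[(2S,3S)-5,7-bis(methoxymethoxy)-2,3-dimethyl-6-(3-methylbut-2-en-1-yl)-4-oxo-3,4-dihydro-2H-chromen-8-yl]hexanoate, via Breslow enaminol 15 (not isolated)
Conditions: 2-mesityl-6,7-dihydro-5H-pyrrolo[2,1-c][1,2,4]triazol-2-ium tetrafluoroborate (20 mol %), DBU (20 mol %), degassed 1,4-dioxane, 80–100 °C
Reagents that add atoms: none
Why: DBU frees the triazolylidene, which adds to the aldehyde and after proton shift gives the nucleophilic Breslow enaminol 15; its carbon bonds to the internal alkene carbon of the butenyl ether while the enaminol O–H proton passes to the terminal CH2 in a concerted, Conia-ene-like event, and loss of the carbene from the resulting alkoxide releases ketone 16. The closest known reaction type is the carbene-catalysed intramolecular hydroacylation of unactivated alkenes in 2-allyloxybenzaldehydes, which gives 3-methylchroman-4-ones. The pyranone ring (O1, C2, C3, C4, C4a, C8a) closes in a 6-exo-trig mode. The new C3 centre is controlled by the existing C2 centre: a chair-like transition state with the C2 methyl and the alkene terminus both pseudo-equatorial leads to the 2,3-trans product, and the amidine base can equilibrate C3 through the enol toward this diequatorial (2S,3S) arrangement. The step needs chemoselectivity for the vinyl group over the prenyl alkene and the ester, and exo over endo closure: the vinyl group is held beside the formyl group by the ortho ether tether, whereas the trisubstituted prenyl alkene is meta to it and the ester cannot be reached. DBU is kept at the level of the catalyst and the temperature moderate so that retro-oxa-Michael opening at C2, which would erode that centre, is avoided.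

Step 10
Reactants: 16 methyl (3S)-3-[(2S,3S)-5,7-bis(methoxymethoxy)-2,3-dimethyl-6-(3-methylbut-2-en-1-yl)-4-oxo-3,4-dihydro-2H-chromen-8-yl]hexanoate
Product: 17 methyl (3S)-3-[(2S,3S)-5,7-dihydroxy-2,3-dimethyl-6-(3-methylbut-2-en-1-yl)-4-oxo-3,4-dihydro-2H-chromen-8-yl]hexanoate
Conditions: 1 M HCl in MeOH, 0 °C to rt; NaHCO3 quench before concentration
Reagents that add atoms: none
Why: Acid-catalysed acetal cleavage (MOM removal by acetal exchange with methanol): both aryl MOM ethers pass to methanol as dimethoxymethane under conditions mild enough to spare the prenyl alkene, and methanol as solvent keeps the side chain as the methyl ester and not as a lactone on the freed 7-hydroxyl.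

**Compound list**

1 | phloroglucinol (benzene-1,3,5-triol) | Oc1cc(O)cc(O)c1 | starting material
2 | ethyl 3-oxohexanoate | CCCC(=O)CC(=O)OCC | starting material
3 | 5,7-dihydroxy-4-propyl-2H-chromen-2-one | CCCC1=CC(=O)Oc2cc(O)cc(O)c12 | intermediate
4 | N-[(5,7-dihydroxy-2-oxo-4-propyl-2H-chromen-8-yl)methylidene]-N-methylanilinium chloride (formed in the flask) | CCCC1=CC(=O)Oc2c(C=[N+](C)c3ccccc3)c(O)cc(O)c12.[Cl-] | intermediate
5 | 5,7-dihydroxy-2-oxo-4-propyl-2H-chromene-8-carbaldehyde | CCCC1=CC(=O)Oc2c(C=O)c(O)cc(O)c12 | intermediate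
6 | 1-bromo-3-methylbut-2-ene (prenyl bromide) | CC(C)=CCBr | starting material
7 | 5,7-dihydroxy-6-(3-methylbut-2-en-1-yl)-2-oxo-4-propyl-2H-chromene-8-carbaldehyde | CCCC1=CC(=O)Oc2c(C=O)c(O)c(CC=C(C)C)c(O)c12 | intermediate
8 | 5,7-bis(methoxymethoxy)-6-(3-methylbut-2-en-1-yl)-2-oxo-4-propyl-2H-chromene-8-carbaldehyde | CCCC1=CC(=O)Oc2c(C=O)c(OCOC)c(CC=C(C)C)c(OCOC)c12 | intermediate
9 | 8-(hydroxymethyl)-5,7-bis(methoxymethoxy)-6-(3-methylbut-2-en-1-yl)-4-propyl-2H-chromen-2-one (formed in the flask) | CCCC1=CC(=O)Oc2c(CO)c(OCOC)c(CC=C(C)C)c(OCOC)c12 | intermediate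
10 | (4S)-8-(hydroxymethyl)-5,7-bis(methoxymethoxy)-6-(3-methylbut-2-en-1-yl)-4-propyl-3,4-dihydro-2H-chromen-2-one | CCC[C@H]1CC(=O)Oc2c1c(OCOC)c(CC=C(C)C)c(OCOC)c2CO | intermediate
11 | (4S)-5,7-bis(methoxymethoxy)-6-(3-methylbut-2-en-1-yl)-2-oxo-4-propyl-3,4-dihydro-2H-chromene-8-carbaldehyde | CCC[C@H]1CC(=O)Oc2c1c(OCOC)c(CC=C(C)C)c(OCOC)c2C=O | intermediate
12 | methyl (3S)-3-[3-formyl-2-hydroxy-4,6-bis(methoxymethoxy)-5-(3-methylbut-2-en-1-yl)phenyl]hexanoate | CCC[C@@H](CC(=O)OC)c1c(OCOC)c(CC=C(C)C)c(OCOC)c(C=O)c1O | intermediate
13 | (2R)-but-3-en-2-ol | C[C@@H](O)C=C | starting material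
14 | methyl (3S)-3-[2-[(2S)-but-3-en-2-yloxy]-3-formyl-4,6-bis(methoxymethoxy)-5-(3-methylbut-2-en-1-yl)phenyl]hexanoate | CCC[C@@H](CC(=O)OC)c1c(OCOC)c(CC=C(C)C)c(OCOC)c(C=O)c1O[C@@H](C)C=C | intermediate
15 | Breslow enaminol of 14: the formyl carbon carries OH and is doubly bonded to C3 of the 2-mesityl-6,7-dihydro-5H-pyrrolo[2,1-c][1,2,4]triazol-3-ylidene unit (formed in the flask) | CCC[C@@H](CC(=O)OC)c1c(OCOC)c(CC=C(C)C)c(OCOC)c(C(O)=C2N(c3c(C)cc(C)cc3C)N=C3CCCN23)c1O[C@@H](C)C=C | intermediate
16 | methyl (3S)-3-[(2S,3S)-5,7-bis(methoxymethoxy)-2,3-dimethyl-6-(3-methylbut-2-en-1-yl)-4-oxo-3,4-dihydro-2H-chromen-8-yl]hexanoate | CCC[C@@H](CC(=O)OC)c1c(OCOC)c(CC=C(C)C)c(OCOC)c2c1O[C@@H](C)[C@H](C)C2=O | intermediate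
17 | methyl (3S)-3-[(2S,3S)-5,7-dihydroxy-2,3-dimethyl-6-(3-methylbut-2-en-1-yl)-4-oxo-3,4-dihydro-2H-chromen-8-yl]hexanoate | CCC[C@@H](CC(=O)OC)c1c(O)c(CC=C(C)C)c(O)c2c1O[C@@H](C)[C@H](C)C2=O | target

**Count and risks**

Total steps: 10. Longest linear sequence: 10 steps (1 to 17); 2, 6 and 13 are bought and enter along the way.

Steps most likely to fail:

1. Step 9. The carbene may add only slowly to an aldehyde flanked by two ortho oxygens, the enaminol may be oxidised by traces of air, and the amidine base may open the product by retro-oxa-Michael reaction and so erode C2. The fallback forms the same bond and ring through an acyl radical and sets out from 14. A thiol-catalysed radical-chain hydroacylation (tert-dodecanethiol, AIBN, chlorobenzene, 80 °C) is used: a thiyl radical abstracts the formyl hydrogen, the aroyl radical closes 6-exo onto the vinyl group, and the primary radical takes hydrogen from the thiol. Without base this should give 16 mixed with its C3 epimer, methyl (3S)-3-[(2S,3R)-5,7-bis(methoxymethoxy)-2,3-dimethyl-6-(3-methylbut-2-en-1-yl)-4-oxo-3,4-dihydro-2H-chromen-8-yl]hexanoate F1. Brief treatment with Et3N in CH2Cl2 at rt should equilibrate F1 to the trans isomer, and the route is rejoined at 16.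

2. Step 3. O-alkylation of either phenoxide and a second, dearomatising C-alkylation may compete with the single C-prenylation. The fallback replaces direct alkylation by a sigmatropic route and sets out from 5. Allyl bromide and K2CO3 in acetone should alkylate the hydroxyl that is not hydrogen-bonded to the aldehyde and give 7-hydroxy-2-oxo-5-(prop-2-en-1-yloxy)-4-propyl-2H-chromene-8-carbaldehyde F2. Claisen rearrangement in N,N-diethylaniline at about 190 °C moves the allyl group to C6, the only free ortho position, to give 5,7-dihydroxy-2-oxo-6-(prop-2-en-1-yl)-4-propyl-2H-chromene-8-carbaldehyde F3. Cross-metathesis of F3 with 2-methylbut-2-ene and the second-generation Grubbs catalyst in CH2Cl2 at 40 °C then gives the prenyl compound, and the route is rejoined at 7.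

3. Step 8. The phenol is flanked on both sides, so the SN2 displacement at a secondary allylic carbon may be slow; allylic transposition to the achiral crotyl ether and partial loss of configuration through an ion pair may intervene, and 12 may relactonise before it couples. The fallback sets C2 by catalyst control and sets out from 12. (E)-But-2-en-1-ol is converted with methyl chloroformate and pyridine into (E)-but-2-en-1-yl methyl carbonate F4. Phenol 12 and F4 are then combined with Pd2(dba)3·CHCl3 (a zerovalent palladium source) and the enantiomer of N,N'-(cyclohexane-1,2-diyl)bis[2-(diphenylphosphanyl)benzamide] that leads to the (S) ether, in CH2Cl2 at rt. The phenol attacks the more substituted end of the crotyl palladium complex, carbon dioxide and methanol are lost, and the route is rejoined at 14.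

**Further compounds**

F1 | step 9 | methyl (3S)-3-[(2S,3R)-5,7-bis(methoxymethoxy)-2,3-dimethyl-6-(3-methylbut-2-en-1-yl)-4-oxo-3,4-dihydro-2H-chromen-8-yl]hexanoate | CCC[C@@H](CC(=O)OC)c1c(OCOC)c(CC=C(C)C)c(OCOC)c2c1O[C@@H](C)[C@@H](C)C2=O
F2 | step 3 | 7-hydroxy-2-oxo-5-(prop-2-en-1-yloxy)-4-propyl-2H-chromene-8-carbaldehyde | C=CCOc1cc(O)c(C=O)c2OC(=O)C=C(CCC)c12
F3 | step 3 | 5,7-dihydroxy-2-oxo-6-(prop-2-en-1-yl)-4-propyl-2H-chromene-8-carbaldehyde | CCCC1=CC(=O)Oc2c(C=O)c(O)c(CC=C)c(O)c12
F4 | step 8 | (E)-but-2-en-1-yl methyl carbonate | C/C=C/COC(=O)OC
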